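Assumption: the target has no stereocentre and no stereogenic double bond, so "single enantiomer" needs no stereocontrol; 1,2,3,4-tetramethoxybenzene and methyl 3-hydroxy-4,5-dimethoxybenzoate are taken as catalogue chemicals.

**Retrosynthetic overview**
- The free 3'-OH is released last by hydrogenolysis of a benzyl ether.
- Ring C (the pyranone) is the only ring formed: its O1–C8a bond is closed by a new photoredox SNAr in which the enol oxygen of a 1,3-diketone displaces an ortho-methoxy group of a pentamethoxyphenyl ketone.
- The diketone comes from a crossed Claisen condensation of pentamethoxyacetophenone with the benzyl-protected B-ring methyl ester.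
- Pentamethoxyacetophenone comes from pentamethoxybenzene (Friedel–Crafts), itself from 1,2,3,4-tetramethoxybenzene by bromination and copper-catalysed methoxylation; rings A and B are bought.

**Route**

Step 1
Reactants: 1 1,2,3,4-tetramethoxybenzene
Product: 2 1-bromo-2,3,4,5-tetramethoxybenzene
Conditions: NBS (1.0 equiv), MeCN, 0 °C to rt
Reagents that add atoms: N-bromosuccinimide, O=C1CCC(=O)N1Br
Why: Electrophilic aromatic bromination; the two free positions of 1 are equivalent, each ortho to one OMe and para to another, and one equivalent of NBS in MeCN stops at the monobromide.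

Step 2
Reactants: 2 1-bromo-2,3,4,5-tetramethoxybenzene
Product: 3 pentamethoxybenzene
Conditions: NaOMe (4 equiv, 25 % in MeOH), CuBr (10 mol %), DMF, 110 °C, N2
Reagents that add atoms: sodium methoxide, [Na+].[O-]C
Why: Copper-catalysed Ullmann-type C–O coupling (methoxylation of an aryl bromide), the classical entry to polymethoxybenzenes, replaces Br by OMe and leaves the other ethers untouched.

Step 3
Reactants: 3 pentamethoxybenzene
Product: 4 1-(2,3,4,5,6-pentamethoxyphenyl)ethan-1-one
Conditions: Ac2O (2 equiv), Sc(OTf)3 (10 mol %), MeNO2, 50 °C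
Reagents that add atoms: acetic anhydride, CC(=O)OC(C)=O
Why: Friedel–Crafts acylation at the only free ring position, which is activated by two ortho and one para OMe; catalytic Sc(OTf)3 with Ac2O is too mild to cleave the aryl methyl ethers that AlCl3 would attack.

Step 4
Reactants: 5 methyl 3-hydroxy-4,5-dimethoxybenzoate
Product: 6 methyl 3-(benzyloxy)-4,5-dimethoxybenzoate
Conditions: BnBr (1.2 equiv), K2CO3 (2 equiv), DMF, 60 °C
Reagents that add atoms: benzyl bromide, BrCc1ccccc1
Why: Williamson ether synthesis on the phenoxide; the benzyl ether survives the strong base of step 5 and the photoredox step and is removed without Lewis acid at the end.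

Step 5
Reactants: 4 1-(2,3,4,5,6-pentamethoxyphenyl)ethan-1-one; 6 methyl 3-(benzyloxy)-4,5-dimethoxybenzoate
Product: 9 1-[3-(benzyloxy)-4,5-dimethoxyphenyl]-3-(2,3,4,5,6-pentamethoxyphenyl)propane-1,3-dione, via sodium enolate 7 (not isolated), via sodium diketonate 8 (not isolated)
Conditions: NaH (2.5 equiv), THF, 0 °C to 65 °C; then 1 M aq. HCl
Reagents that add atoms: none
Why: Crossed Claisen condensation of a methyl ketone enolate with a non-enolisable aryl ester, driven to completion by deprotonation of the 1,3-diketone to its sodium chelate; the ketone can enolise only at its methyl group.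

Step 6
Reactants: 9 1-[3-(benzyloxy)-4,5-dimethoxyphenyl]-3-(2,3,4,5,6-pentamethoxyphenyl)propane-1,3-dione
Product: 10 2-[3-(benzyloxy)-4,5-dimethoxyphenyl]-5,6,7,8-tetramethoxy-4H-chromen-4-one
Conditions: 3,6-di-tert-butyl-9-mesityl-10-phenylacridinium tetrafluoroborate (5 mol %), DCE/HFIP 4:1 (0.05 M), 450 nm LEDs, N2, 30 °C
Reagents that add atoms: none
Why: Proposed new method: an intramolecular cation-radical-accelerated SNAr in which the enol oxygen of the diketone displaces an ortho-methoxy group to close the pyranone ring — the excited acridinium (about +2.1 V vs SCE) oxidises the pentamethoxyphenyl ring (the most electron-rich π-system of 9) to its radical cation, the enol OH adds at the ipso carbon of an ortho C–OMe (both ortho positions carry OMe and are equivalent, so only one ring closure is possible), the oxonium proton passes to the geminal methoxy group with help from HFIP, methanol leaves to give the chromone radical cation, and back electron transfer from the acridine radical (or chain transfer from another molecule of 9) makes the cycle redox-neutral with no stereocentre formed; the closest known reaction types are the acridinium-photocatalysed cation-radical SNAr of methoxyarenes with azoles and ammonia (intermolecular, N-nucleophiles) and the thermal base-mediated SNAr closure of 1-(2-fluoro- or 2-nitroaryl)-1,3-diketones to flavones, neither of which uses an enol oxygen nucleophile with a methoxide leaving group.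

Step 7
Reactants: 10 2-[3-(benzyloxy)-4,5-dimethoxyphenyl]-5,6,7,8-tetramethoxy-4H-chromen-4-one
Product: 11 2-(3-hydroxy-4,5-dimethoxyphenyl)-5,6,7,8-tetramethoxy-4H-chromen-4-one
Conditions: H2 (1 atm), 10 % Pd/C, EtOAc/MeOH 1:1, rt
Reagents that add atoms: none
Why: Palladium-catalysed hydrogenolysis of the benzyl aryl ether; the chromone C2=C3 bond, the carbonyl and the six methyl ethers are inert at 1 atm and room temperature, and no Lewis acid is present that could cleave the chelation-prone 5-OMe.

**Compound list**
1 | 1,2,3,4-tetramethoxybenzene | COc1ccc(OC)c(OC)c1OC | starting material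
2 | 1-bromo-2,3,4,5-tetramethoxybenzene | COc1cc(Br)c(OC)c(OC)c1OC | intermediate
3 | pentamethoxybenzene | COc1cc(OC)c(OC)c(OC)c1OC | intermediate
4 | 1-(2,3,4,5,6-pentamethoxyphenyl)ethan-1-one | CC(=O)c1c(OC)c(OC)c(OC)c(OC)c1OC | intermediate
5 | methyl 3-hydroxy-4,5-dimethoxybenzoate | COC(=O)c1cc(O)c(OC)c(OC)c1 | starting material
6 | methyl 3-(benzyloxy)-4,5-dimethoxybenzoate | COC(=O)c1cc(OCc2ccccc2)c(OC)c(OC)c1 | intermediate
7 | sodium 1-(pentamethoxyphenyl)ethen-1-olate (sodium enolate of 4; not isolated) | [Na+].[O-]C(=C)c1c(OC)c(OC)c(OC)c(OC)c1OC | intermediate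
8 | sodium (Z)-enolate of diketone 9 (chelated sodium diketonate; not isolated) | [Na+].[O-]/C(=C\C(=O)c1c(OC)c(OC)c(OC)c(OC)c1OC)c1cc(OC)c(OC)c(OCc2ccccc2)c1 | intermediate
9 | 1-[3-(benzyloxy)-4,5-dimethoxyphenyl]-3-(2,3,4,5,6-pentamethoxyphenyl)propane-1,3-dione (achiral; mainly the H-bonded enol in solution) | O=C(CC(=O)c1c(OC)c(OC)c(OC)c(OC)c1OC)c1cc(OC)c(OC)c(OCc2ccccc2)c1 | intermediate
10 | 2-[3-(benzyloxy)-4,5-dimethoxyphenyl]-5,6,7,8-tetramethoxy-4H-chromen-4-one | COc1cc(-c2cc(=O)c3c(OC)c(OC)c(OC)c(OC)c3o2)cc(OCc2ccccc2)c1OC | intermediate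
11 | 2-(3-hydroxy-4,5-dimethoxyphenyl)-5,6,7,8-tetramethoxy-4H-chromen-4-one (3'-hydroxy-5,6,7,8,4',5'-hexamethoxyflavone; achiral) | COc1cc(-c2cc(=O)c3c(OC)c(OC)c(OC)c(OC)c3o2)cc(O)c1OC | target

**Total step count:** 7
**Longest linear sequence:** 6 steps (1 → 2 → 3 → 4 → 9 → 10 → 11)

**Three steps most likely to fail**

Step 6 (the proposed new step). The hole may sit on the enol or the B-ring instead of ring A, and the ipso adduct may revert faster than methanol leaves. The fallback is known chemistry: chelation-controlled ortho-demethylation, a Baker–Venkataraman-type diketone synthesis and acid cyclodehydration. It sets out from 4 and 6 and comes back to the route at 10. BCl3 (1.05 equiv, CH2Cl2, −78 to 0 °C) cleaves one of the two equivalent ortho-methoxy groups of 4 and gives 1-(2-hydroxy-3,4,5,6-tetramethoxyphenyl)ethan-1-one F1. Claisen condensation of this with ester 6 (LiHMDS, 3.5 equiv, THF, −78 °C to rt, aqueous acid work-up) gives 1-[3-(benzyloxy)-4,5-dimethoxyphenyl]-3-(2-hydroxy-3,4,5,6-tetramethoxyphenyl)propane-1,3-dione F2. Cyclodehydration (cat. p-TsOH, toluene, reflux) then gives 10.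

Step 3. The only free position is flanked by two OMe groups, so acylation may be slow or reversible, and a Lewis acid may cleave an ortho ether. The fallback reverses the polarity (directed ortho-metalation instead of electrophilic substitution); it sets out from 3 and comes back at 4. n-BuLi (1.1 equiv, THF, 0 °C) removes the single ring proton, which lies between two OMe groups, and gives (pentamethoxyphenyl)lithium F3. Addition of N-methoxy-N-methylacetamide at −78 °C gives the chelated tetrahedral adduct lithium 1-[methoxy(methyl)amino]-1-(pentamethoxyphenyl)ethan-1-olate F4, which collapses to 4 on quenching with 1 M HCl.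

Step 2. The electron-rich, ortho-substituted bromide may undergo reductive debromination back to 1 instead of coupling. The fallback splits the C–O bond formation into a palladium-catalysed hydroxylation and a separate O-methylation; it sets out from 2 and comes back at 3. Pd2(dba)3 (1 mol %), t-BuXPhos (4 mol %) and KOH (3 equiv) in dioxane/water at 100 °C, followed by acidification, give 2,3,4,5-tetramethoxyphenol F5. Methylation with MeI and K2CO3 in acetone at reflux gives 3.

**Further compounds**
F1 | step 6 | 1-(2-hydroxy-3,4,5,6-tetramethoxyphenyl)ethan-1-one | CC(=O)c1c(O)c(OC)c(OC)c(OC)c1OC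
F2 | step 6 | 1-[3-(benzyloxy)-4,5-dimethoxyphenyl]-3-(2-hydroxy-3,4,5,6-tetramethoxyphenyl)propane-1,3-dione | O=C(CC(=O)c1c(O)c(OC)c(OC)c(OC)c1OC)c1cc(OC)c(OC)c(OCc2ccccc2)c1
F3 | step 3 | (pentamethoxyphenyl)lithium | [Li]c1c(OC)c(OC)c(OC)c(OC)c1OC
F4 | step 3 | lithium 1-[methoxy(methyl)amino]-1-(pentamethoxyphenyl)ethan-1-olate | CC(O[Li])(N(C)OC)c1c(OC)c(OC)c(OC)c(OC)c1OC
F5 | step 2 | 2,3,4,5-tetramethoxyphenol | COc1cc(O)c(OC)c(OC)c1OC
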